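**Proposed synthesis of 2,6-bis(4-hydroxybenzyl)-3-hydroxy-5,3′-dimethoxybibenzyl (18) by aldol folding of a linear tetraketone**

## The problem

The target 18 is a bibenzyl whose ring A is pentasubstituted. The arylethyl chain at C1 is flanked by 4-hydroxybenzyl groups at C2 and C6, these by oxygen at C3 (free OH) and C5 (OMe), and only C4 carries hydrogen. There is no stereocentre, so the difficulty is purely regiochemical: three contiguous carbon substituents must be set between two oxygens, and electrophilic substitution cannot be trusted because C4 and the anisole-type ring B are both activated. Ring A would be mirror-symmetric through C1 and C4 but for OH at C3 against OMe at C5, so any route through the symmetrical resorcinol must tell two equivalent hydroxyls apart. Three free phenols, two of them in 4-hydroxybenzyl units that give quinone methides on oxidation or under strong Lewis acid, argue for benzyl ether protection to the last step and a reductive finish. The enabling feature is the 1,3-relationship of the C3 and C5 oxygens with unsubstituted C4 between them. If the benzylic carbon on C2 is written as a ketone, ring A and that carbon are the aldol fold of a linear 1,3,5,7-tetraketone that already holds every ring carbon, both ring oxygens and the C6 and C1 branches in order. The same ketone later hydrogen-bonds the C3 hydroxyl and so breaks the symmetry for the methylation.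

## Retrosynthesis

**18 from 15.** No skeletal bond is cut. The benzylic CH2 on C2 is traced back to a diaryl ketone and the two 4-hydroxybenzyl phenols to benzyl ethers, giving ketone 15. Cutting the C2–CH2 bond instead (a Friedel–Crafts benzylation) would have to choose between C2, C4 and ring B. The forward step is one hydrogenation over palladium on carbon in acid: both O-benzyl groups are cleaved (to 16) and the electron-rich diaryl C=O is removed through benzhydrol 17, while two aryl methyl ethers survive.

**15 from 14.** The O–CH3 bond at C5 is cut. In resorcinol ketone 14 the C3 hydroxyl is held in a hydrogen bond to the ketone, whereas the C5 hydroxyl is para to it, more acidic and free. One equivalent of iodomethane with a weak base should therefore alkylate C5 only. The methyl cannot be carried earlier, because both oxygens are carbonyls in the chain.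

**14 from 12.** The C1–C2 bond of ring A is cut, which opens the ring to tetraketone 12. Its chain carbons are written c1 to c9 from the aroyl carbonyl: c1, c3, c5 and c7 are carbonyls, c6 carries the benzyl group, and c8–c9 lead to ring B. The alternative cut, C1–C6, would need a nucleophile on a carbon that becomes quaternary and an attack on the deactivated aryl ketone. Cuts at ring C–C bonds next to oxygen would be Claisen closures requiring an ester and would give a phloroglucinol pattern. Precursor 12 is acyclic, and its one stereocentre (c6) is lost on aromatisation. The forward reaction is a mild-base aldol of the doubly activated c2 methylene onto ketone c7 (aldol 13), then loss of water.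

**12 from 7 and 9.** The c6–c7 bond is cut, giving triketone 7 and Weinreb amide 9. A cut at c4–c5 or c2–c3 would need a β-keto ester as acyl donor, whose own enolate shuts it down. The c6–c7 cut uses the only α-position left in 7 once c2 and c4 are deprotonated (trianion 10). An amide is preferred to the ester because the chelated adduct 11 survives until quench, so the acidic c6–H of the product never meets the polyanion.

**9 from 8.** The amide C–N bond is cut back to commercial methyl ester 8 (one step).

**7 from 4 and 5.** The c1–c2 bond is cut, giving diketone 4 and benzoate 5. The acyl donor has no α-hydrogen, which is the best case for polyanion acylation. The forward step asks that the dianion of 4 (6) forms at the methyl terminus rather than at the methylene terminus.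

**4 from 1 and 2.** The bond between the terminal carbon of acetylacetone 1 and the benzylic carbon of chloride 2 is cut. The forward step is alkylation of dianion 3 at its terminal carbanion. The carbon so introduced ends up as the C6 benzyl group of ring A.

## Roads not taken

**Alternative 1: conjunctive coupling across the ethylene bridge.**
- Cut: the C1–bridge bond and the bridge–ring B bond, around a vinyl unit.
- Forward key step: ring A bromide A1 is lithiated and added to vinylboronic acid pinacol ester A2. With 3-methoxyphenyl triflate A3 and Pd(OAc)2/bisphosphine, the arylpalladium species (divalent palladium) triggers a 1,2-shift of the ring A aryl from boron to carbon while ring B adds to the terminal carbon, giving boronate A4.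
- Merits: convergent and mild, and the best of the four plans for varying ring B.
- Weak points: A1 already carries all five ring A substituents, so the real problem is only moved into its preparation, including the OBn/OMe differentiation of a symmetrical precursor. The migrating aryl is 2,6-dibenzylated, far more hindered than this shift is known to tolerate. The aryllithium sits next to two acidic diarylmethane CH2 groups. A4 has a C–B bond and a stereocentre that the target does not need, so a protodeboronation is added before the final hydrogenolysis.
- Comparison: the chosen plan builds ring A itself from acyclic pieces in about the number of steps A1 alone would cost.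

**Alternative 2: Catellani three-component assembly.**
- Cut: both C–benzyl bonds (C2, C6) and the C1–alkene bond.
- Forward key step: iodide A5, two equivalents of chloride 2 and 3-methoxystyrene A6 combine under Catellani conditions (Pd(OAc)2, a triarylphosphine, the strained-alkene mediator, Cs2CO3) to give stilbene A7. One hydrogenation then reduces the alkene and removes three benzyl groups.
- Merits: three bonds in one step and a global reductive finish. On paper this is the shortest route, about four steps against seven here, and that must be conceded.
- Weak points: both ortho C–H positions of A5 lie between the palladium-bearing carbon and an alkoxy carbon, and ortho functionalisation next to a meta substituent is the known weak spot of this chemistry; here it must succeed twice. Benzyl chlorides are uncommon partners for the palladacycle, and an electron-rich one also adds directly to zerovalent palladium, opening a benzyl–Heck channel with A6. Mono- and dibenzylated products would be hard to separate. A5 itself needs mono-differentiation of a symmetrical iodoresorcinol.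
- Comparison: the chosen plan is longer but sets against this positional certainty (every substituent is written into the chain), the OH/OMe distinction by chelation, and no dependence on an unprecedented double ortho-benzylation.

**Alternative 3: Michael–Claisen annulation, aromatised late.**
- Cut: C6–C1 (Michael) and C4–C5 (Claisen).
- Forward key step: NaOMe adds malonate A8 to the β-carbon of α-benzyl enone A9, and the methyl ketone enolate of the adduct closes onto one ester, giving dione ester A10.
- Merits: cheap reagents and all ring carbons in place after one operation.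
- Weak points: the Michael step joins a tertiary malonate anion to a β-substituted, α-branched enone, forming a quaternary centre next to a tertiary one, which is reversible and hindered. A10 is then three adjustments from an arene: ester hydrolysis, decarboxylation and dehydrogenation in the presence of benzyl ethers and diarylmethane positions. The resulting resorcinol A11 is mirror-symmetric, so its mono-methylation is statistical. Stereocentres are made only to be destroyed.
- Comparison: the chosen plan reaches the aromatic oxidation level directly and delivers the two oxygens already differentiated. Alternative 3 is better only in avoiding polyanion chemistry.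

Key step: step 5

Assumption: the SMILES string defines the target (ring A: OH at C3, OMe at C5; ring B: one OMe meta to the bridge), and LiN(iPr)2 is used as a purchased solution.

## Route

Step 1
Reactants: 1 pentane-2,4-dione (acetylacetone); 2 4-(benzyloxy)benzyl chloride
Product: 4 6-[4-(benzyloxy)phenyl]hexane-2,4-dione, via dilithium 1,3-dianion of pentane-2,4-dione 3 (not isolated)
Conditions: LiN(iPr)2 (2.1 equiv), THF, 0 °C; then 2, 0 °C → rt; aq. NH4Cl
Reagents that add atoms: none
Why: C-alkylation of a β-diketone 1,3-dianion; the terminal carbanion is far more nucleophilic than the central enolate carbon, so the reactive benzylic chloride should be taken up at the methyl carbon only.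

Step 2
Reactants: 4 6-[4-(benzyloxy)phenyl]hexane-2,4-dione; 5 methyl 4-(benzyloxy)benzoate
Product: 7 1,7-bis[4-(benzyloxy)phenyl]heptane-1,3,5-trione, via dilithium dianion of diketone 6 (not isolated)
Conditions: LiN(iPr)2 (3.1 equiv), THF, 0 °C; then 5, 0 °C → rt; cold dilute HCl to pH 5
Reagents that add atoms: none
Why: Claisen-type aroylation of a β-diketone dianion by an ester without α-hydrogen; the second deprotonation is expected at the methyl rather than the methylene terminus, and the third equivalent of base takes up the more acidic triketone so that dianion 6 is not quenched by product.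

Step 3
Reactants: 8 methyl 3-(3-methoxyphenyl)propanoate
Product: 9 N-methoxy-N-methyl-3-(3-methoxyphenyl)propanamide
Conditions: MeNH(OMe)·HCl (1.5 equiv), iPrMgCl (3.0 equiv), THF, −20 → 0 °C; aq. NH4Cl
Reagents that add atoms: N,O-dimethylhydroxylamine hydrochloride, CNOC.Cl
Why: Weinreb amide synthesis by aminolysis of an ester with the chloromagnesium amide formed in the flask; the chelated tetrahedral magnesium adduct stops the reaction at the amide.

Step 4
Reactants: 7 1,7-bis[4-(benzyloxy)phenyl]heptane-1,3,5-trione; 9 N-methoxy-N-methyl-3-(3-methoxyphenyl)propanamide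
Product: 12 1-[4-(benzyloxy)phenyl]-6-[4-(benzyloxy)benzyl]-9-(3-methoxyphenyl)nonane-1,3,5,7-tetraone (racemic at c6), via trilithium trianion of triketone 10 (not isolated), via trilithium tetrahedral adduct 11 (not isolated)
Conditions: LiN(iPr)2 (3.1 equiv), THF, 0 °C; then 9, −20 → 0 °C; cold dilute HCl to pH 5, 0 °C; used crude
Reagents that add atoms: none
Why: Claisen-type acylation of a 1,3,5-triketone trianion at its terminal carbanion with a Weinreb amide; after c2 and c4 are deprotonated, c6 is the only α-position left, so the site is fixed, and adduct 11 holds until the quench, which keeps the acidic c6–H of the product away from the polyanion.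

Step 5
Reactants: 12 1-[4-(benzyloxy)phenyl]-6-[4-(benzyloxy)benzyl]-9-(3-methoxyphenyl)nonane-1,3,5,7-tetraone
Product: 14 [4-(benzyloxy)phenyl]{3-[4-(benzyloxy)benzyl]-4,6-dihydroxy-2-[2-(3-methoxyphenyl)ethyl]phenyl}methanone, via aldol adduct 13 (not isolated)
Conditions: K2CO3 (2 equiv), iPrOH–THF, rt; then 1 M HCl, rt
Reagents that add atoms: none
Why: Carbonate deprotonates the most acidic, doubly activated c2 methylene (between aroyl carbonyl c1 and ketone c3), and the enolate carbon adds to ketone c7, which carries the arylethyl chain, forming the C1–C2 bond of ring A and giving aldol 13. Acidification dehydrates 13 across the new bond and the two remaining ring carbonyls (c3, c5) enolise, so aromatisation makes the closure irreversible. The closest known reaction type is the base-induced aldol cyclisation of 1,3,5,7-tetraketones and 3,5,7-triketo esters to acylresorcinols and resorcylates, the laboratory model of polyketide folding. Ring A closes in the 6-(enolendo)-exo-trig mode. No stereocentre is set: those of 13 and the c6 centre of 12 disappear on aromatisation. The step needs site selectivity among three six-ring aldol modes: attack of c6 on aryl ketone c1 would give a quaternary ring carbon that cannot aromatise and so stays reversible, and attack of the c8 methylene on c3 needs a singly activated, much less acidic nucleophile. The benzyl group on c6 also makes the c5/c7 diketone less acidic and less enolised than the c1/c3 unit, so c7 stays a ketone while c2 is the enolate, and isopropanol is chosen over methanol to hold back retro-Claisen cleavage.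

Step 6
Reactants: 14 [4-(benzyloxy)phenyl]{3-[4-(benzyloxy)benzyl]-4,6-dihydroxy-2-[2-(3-methoxyphenyl)ethyl]phenyl}methanone
Product: 15 [4-(benzyloxy)phenyl]{3-[4-(benzyloxy)benzyl]-6-hydroxy-4-methoxy-2-[2-(3-methoxyphenyl)ethyl]phenyl}methanone
Conditions: MeI (1.1 equiv), K2CO3 (1.2 equiv), acetone, rt → 40 °C
Reagents that add atoms: iodomethane, CI
Why: Williamson O-methylation of the hydroxyl para to the ketone (ring A C5); the ortho hydroxyl (C3) is tied into a six-membered hydrogen bond with the carbonyl and is less acidic and less nucleophilic, the usual basis for mono-alkylating 2,4-dihydroxyaryl ketones.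

Step 7
Reactants: 15 [4-(benzyloxy)phenyl]{3-[4-(benzyloxy)benzyl]-6-hydroxy-4-methoxy-2-[2-(3-methoxyphenyl)ethyl]phenyl}methanone
Product: 18 2,4-bis(4-hydroxybenzyl)-5-methoxy-3-[2-(3-methoxyphenyl)ethyl]phenol (the target), via debenzylated ketone 16 (not isolated), via racemic benzhydrol 17 (not isolated)
Conditions: H2 (4 atm), Pd/C (10 wt% palladium on carbon), EtOAc–AcOH, HClO4 (cat.), rt → 40 °C
Reagents that add atoms: none
Why: Catalytic hydrogenolysis; the O-benzyl groups should go first (16), then the diaryl ketone is hydrogenated to benzhydrol 17, which ionises readily in acid because of the ortho-hydroxy, para-methoxy and para′-hydroxy donors and is hydrogenolysed to the CH2; aryl methyl ethers and the arenes are inert to Pd/C under these conditions.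

## Compound list

1 | pentane-2,4-dione (acetylacetone) | CC(=O)CC(C)=O | starting material
2 | 4-(benzyloxy)benzyl chloride | ClCc1ccc(OCc2ccccc2)cc1 | starting material
3 | dilithium 1,3-dianion of pentane-2,4-dione | [Li+].[Li+].C=C([O-])C=C(C)[O-] | intermediate
4 | 6-[4-(benzyloxy)phenyl]hexane-2,4-dione | CC(=O)CC(=O)CCc1ccc(OCc2ccccc2)cc1 | intermediate
5 | methyl 4-(benzyloxy)benzoate | COC(=O)c1ccc(OCc2ccccc2)cc1 | starting material
6 | dilithium dianion of 4 (terminal CH2 and central CH deprotonated) | [Li+].[Li+].C=C([O-])C=C([O-])CCc1ccc(OCc2ccccc2)cc1 | intermediate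
7 | 1,7-bis[4-(benzyloxy)phenyl]heptane-1,3,5-trione | O=C(CC(=O)CC(=O)CCc1ccc(OCc2ccccc2)cc1)c1ccc(OCc2ccccc2)cc1 | intermediate
8 | methyl 3-(3-methoxyphenyl)propanoate | COC(=O)CCc1cccc(OC)c1 | starting material
9 | N-methoxy-N-methyl-3-(3-methoxyphenyl)propanamide | CON(C)C(=O)CCc1cccc(OC)c1 | intermediate
10 | trilithium trianion of 7 (c2, c4 and c6 deprotonated) | [Li+].[Li+].[Li+].[O-]C(=CC([O-])=CC([O-])=CCc1ccc(OCc2ccccc2)cc1)c1ccc(OCc2ccccc2)cc1 | intermediate
11 | trilithium tetrahedral adduct of 10 and 9 (alkoxide at c7, dienolate over c1–c4; racemic mixture of diastereomers) | [Li+].[Li+].[Li+].COc1cccc(CCC([O-])(N(C)OC)C(Cc2ccc(OCc3ccccc3)cc2)C(=O)C=C([O-])C=C([O-])c2ccc(OCc3ccccc3)cc2)c1 | intermediate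
12 | 1-[4-(benzyloxy)phenyl]-6-[4-(benzyloxy)benzyl]-9-(3-methoxyphenyl)nonane-1,3,5,7-tetraone (racemic at c6, drawn as the tetraketo tautomer) | COc1cccc(CCC(=O)C(Cc2ccc(OCc3ccccc3)cc2)C(=O)CC(=O)CC(=O)c2ccc(OCc3ccccc3)cc2)c1 | intermediate
13 | 6-[4-(benzyloxy)benzoyl]-4-[4-(benzyloxy)benzyl]-5-hydroxy-5-[2-(3-methoxyphenyl)ethyl]cyclohexane-1,3-dione (mixture of diastereomers) | COc1cccc(CCC2(O)C(Cc3ccc(OCc4ccccc4)cc3)C(=O)CC(=O)C2C(=O)c2ccc(OCc3ccccc3)cc2)c1 | intermediate
14 | [4-(benzyloxy)phenyl]{3-[4-(benzyloxy)benzyl]-4,6-dihydroxy-2-[2-(3-methoxyphenyl)ethyl]phenyl}methanone | COc1cccc(CCc2c(C(=O)c3ccc(OCc4ccccc4)cc3)c(O)cc(O)c2Cc2ccc(OCc3ccccc3)cc2)c1 | intermediate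
15 | [4-(benzyloxy)phenyl]{3-[4-(benzyloxy)benzyl]-6-hydroxy-4-methoxy-2-[2-(3-methoxyphenyl)ethyl]phenyl}methanone | COc1cccc(CCc2c(C(=O)c3ccc(OCc4ccccc4)cc3)c(O)cc(OC)c2Cc2ccc(OCc3ccccc3)cc2)c1 | intermediate
16 | (4-hydroxyphenyl){6-hydroxy-3-(4-hydroxybenzyl)-4-methoxy-2-[2-(3-methoxyphenyl)ethyl]phenyl}methanone | COc1cccc(CCc2c(C(=O)c3ccc(O)cc3)c(O)cc(OC)c2Cc2ccc(O)cc2)c1 | intermediate
17 | 2-[hydroxy(4-hydroxyphenyl)methyl]-4-(4-hydroxybenzyl)-5-methoxy-3-[2-(3-methoxyphenyl)ethyl]phenol (racemic) | COc1cccc(CCc2c(C(O)c3ccc(O)cc3)c(O)cc(OC)c2Cc2ccc(O)cc2)c1 | intermediate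
18 | 2,4-bis(4-hydroxybenzyl)-5-methoxy-3-[2-(3-methoxyphenyl)ethyl]phenol (2,6-bis(4-hydroxybenzyl)-3-hydroxy-5,3′-dimethoxybibenzyl; no stereocentre) | COc1cccc(CCc2c(Cc3ccc(O)cc3)c(O)cc(OC)c2Cc2ccc(O)cc2)c1 | target

## Step count and risks

Total: 7 steps. Longest linear sequence: 6 steps (steps 1, 2, 4, 5, 6, 7 from acetylacetone 1); step 3 is a one-step side branch.

**Step 5 (key step).** The most likely failure is diversion of the open chain before carbon–carbon closure. Tetraketone 12 can cyclodehydrate through oxygen to 4-pyranones during its acidic isolation or during the acid finish. In base, the non-enolised, 2-substituted c5/c7 diketone can suffer retro-Claisen loss of the c7 acyl group, the more so because c7 is hindered by the c6 benzyl. Closure through the singly activated c8 methylene is the smaller risk. The fallback carries the chain in masked form. It sets out from 7, which is cyclodehydrated (p-TsOH, toluene, reflux with removal of water) to 2-[4-(benzyloxy)phenyl]-6-{2-[4-(benzyloxy)phenyl]ethyl}-4H-pyran-4-one F1. Lateral deprotonation with LiN(SiMe3)2 at the CH2 next to the pyranone ring (the former c6) and acylation with 9 should give 2-[4-(benzyloxy)phenyl]-6-{1-[4-(benzyloxy)phenyl]-5-(3-methoxyphenyl)-3-oxopentan-2-yl}-4H-pyran-4-one F2, a storable equivalent of 12. Warm KOH in aqueous dioxane opens the pyranone by conjugate addition of hydroxide, and the freed polyanion closes in the same flask, rejoining the route at 14 without free 12 ever passing through acid.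

**Step 4.** The trianion may form incompletely at the secondary c6 position, or it may act on amide 9 as a base (α-deprotonation, or base-induced loss of formaldehyde from the N-methoxy group) instead of being acylated at a hindered carbanion. The fallback places the branch by central alkylation of a β-diketone monoanion and makes the last bond by aroylation at a methyl terminus. It sets out from 1: dianion 3 and 3-methoxybenzyl chloride give 6-(3-methoxyphenyl)hexane-2,4-dione F3. K2CO3 and 2 in acetone give 3-[4-(benzyloxy)benzyl]-6-(3-methoxyphenyl)hexane-2,4-dione F4. Its dianion (LiN(iPr)2, methyl terminus) is acetylated with N-methoxy-N-methylacetamide to 5-[4-(benzyloxy)benzyl]-8-(3-methoxyphenyl)octane-2,4,6-trione F5. The trianion of F5 is aroylated at its methyl terminus with 5, which rejoins the route at 12.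

**Step 7.** Reduction may stall at the ketone or benzhydrol stage because the carbonyl has two ortho substituents and is twisted. Under the acid it needs, the benzhydryl cation may instead alkylate ring B intramolecularly (a seven-membered Friedel–Crafts closure). The fallback removes the benzylic oxygen with hydride under basic conditions. It sets out from 15: ethyl chloroformate and Et3N (THF, 0 °C) give 2-[4-(benzyloxy)benzoyl]-4-[4-(benzyloxy)benzyl]-5-methoxy-3-[2-(3-methoxyphenyl)ethyl]phenyl ethyl carbonate F6. NaBH4 in aqueous THF reduces the ketone, the carbonate migrates to the new alkoxide and is eliminated to an ortho-quinone methide, and this is reduced to 2,4-bis[4-(benzyloxy)benzyl]-5-methoxy-3-[2-(3-methoxyphenyl)ethyl]phenol F7. Neutral hydrogenolysis (H2, Pd/C, EtOAc–EtOH) of the two benzyl ethers then arrives at 18.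

**Step 2.** Part of the second deprotonation of 4 may occur at the methylene terminus, giving a branched triketone, and the more acidic product may quench dianion 6 and stall conversion. The fallback inverts the order so that only methyl termini are present when the aroyl group is introduced. It sets out from 1: dianion 3 is aroylated with 5 to 1-[4-(benzyloxy)phenyl]hexane-1,3,5-trione F8, and the trianion of F8 (LiN(iPr)2, 3 equiv) is alkylated at its terminal carbanion with 2, rejoining the route at 7.

## Further compounds

F1 | step 5 | 2-[4-(benzyloxy)phenyl]-6-{2-[4-(benzyloxy)phenyl]ethyl}-4H-pyran-4-one | O=c1cc(CCc2ccc(OCc3ccccc3)cc2)oc(-c2ccc(OCc3ccccc3)cc2)c1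
F2 | step 5 | 2-[4-(benzyloxy)phenyl]-6-{1-[4-(benzyloxy)phenyl]-5-(3-methoxyphenyl)-3-oxopentan-2-yl}-4H-pyran-4-one (racemic) | COc1cccc(CCC(=O)C(Cc2ccc(OCc3ccccc3)cc2)c2cc(=O)cc(-c3ccc(OCc4ccccc4)cc3)o2)c1
F3 | step 4 | 6-(3-methoxyphenyl)hexane-2,4-dione | CC(=O)CC(=O)CCc1cccc(OC)c1
F4 | step 4 | 3-[4-(benzyloxy)benzyl]-6-(3-methoxyphenyl)hexane-2,4-dione (racemic) | CC(=O)C(Cc1ccc(OCc2ccccc2)cc1)C(=O)CCc1cccc(OC)c1
F5 | step 4 | 5-[4-(benzyloxy)benzyl]-8-(3-methoxyphenyl)octane-2,4,6-trione (racemic) | CC(=O)CC(=O)C(Cc1ccc(OCc2ccccc2)cc1)C(=O)CCc1cccc(OC)c1
F6 | step 7 | 2-[4-(benzyloxy)benzoyl]-4-[4-(benzyloxy)benzyl]-5-methoxy-3-[2-(3-methoxyphenyl)ethyl]phenyl ethyl carbonate | CCOC(=O)Oc1cc(OC)c(Cc2ccc(OCc3ccccc3)cc2)c(CCc2cccc(OC)c2)c1C(=O)c1ccc(OCc2ccccc2)cc1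
F7 | step 7 | 2,4-bis[4-(benzyloxy)benzyl]-5-methoxy-3-[2-(3-methoxyphenyl)ethyl]phenol | COc1cccc(CCc2c(Cc3ccc(OCc4ccccc4)cc3)c(O)cc(OC)c2Cc2ccc(OCc3ccccc3)cc2)c1
F8 | step 2 | 1-[4-(benzyloxy)phenyl]hexane-1,3,5-trione | CC(=O)CC(=O)CC(=O)c1ccc(OCc2ccccc2)cc1
A1 | alternative 1 | 1-(benzyloxy)-2,4-bis[4-(benzyloxy)benzyl]-3-bromo-5-methoxybenzene | COc1cc(OCc2ccccc2)c(Cc2ccc(OCc3ccccc3)cc2)c(Br)c1Cc1ccc(OCc2ccccc2)cc1
A2 | alternative 1 | vinylboronic acid pinacol ester (2-ethenyl-4,4,5,5-tetramethyl-1,3,2-dioxaborolane) | C=CB1OC(C)(C)C(C)(C)O1
A3 | alternative 1 | 3-methoxyphenyl trifluoromethanesulfonate | COc1cccc(OS(=O)(=O)C(F)(F)F)c1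
A4 | alternative 1 | 2-{1-[3-(benzyloxy)-2,6-bis[4-(benzyloxy)benzyl]-5-methoxyphenyl]-2-(3-methoxyphenyl)ethyl}-4,4,5,5-tetramethyl-1,3,2-dioxaborolane (racemic) | COc1cccc(CC(B2OC(C)(C)C(C)(C)O2)c2c(Cc3ccc(OCc4ccccc4)cc3)c(OCc3ccccc3)cc(OC)c2Cc2ccc(OCc3ccccc3)cc2)c1
A5 | alternative 2 | 1-(benzyloxy)-3-iodo-5-methoxybenzene | COc1cc(I)cc(OCc2ccccc2)c1
A6 | alternative 2 | 3-methoxystyrene | COc1cccc(C=C)c1
A7 | alternative 2 | (E)-3-(benzyloxy)-2,6-bis[4-(benzyloxy)benzyl]-5,3′-dimethoxystilbene | COc1cccc(/C=C/c2c(Cc3ccc(OCc4ccccc4)cc3)c(OCc3ccccc3)cc(OC)c2Cc2ccc(OCc3ccccc3)cc2)c1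
A8 | alternative 3 | dimethyl 2-[4-(benzyloxy)benzyl]malonate | COC(=O)C(Cc1ccc(OCc2ccccc2)cc1)C(=O)OC
A9 | alternative 3 | (E)-3-[4-(benzyloxy)benzyl]-6-(3-methoxyphenyl)hex-3-en-2-one | CC(=O)/C(Cc1ccc(OCc2ccccc2)cc1)=C/CCc1cccc(OC)c1
A10 | alternative 3 | methyl 1,3-bis[4-(benzyloxy)benzyl]-2-[2-(3-methoxyphenyl)ethyl]-4,6-dioxocyclohexane-1-carboxylate (diastereomer mixture) | COC(=O)C1(Cc2ccc(OCc3ccccc3)cc2)C(CCc2cccc(OC)c2)C(Cc2ccc(OCc3ccccc3)cc2)C(=O)CC1=O
A11 | alternative 3 | 4,6-bis[4-(benzyloxy)benzyl]-5-[2-(3-methoxyphenyl)ethyl]benzene-1,3-diol | COc1cccc(CCc2c(Cc3ccc(OCc4ccccc4)cc3)c(O)cc(O)c2Cc2ccc(OCc3ccccc3)cc2)c1
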